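| setting | ochre | teal | grey | violet |
|---|---|---|---|---|
| starting material | 150 mM | 150 mM | 150 mM | 50.0 mM |
| coupling partner | 120 mM | 120 mM | 360 mM | 20.0 mM |
| target |  | 45.0 mM |  |  |
| time |  |  |  | 16 min |

- ochre run (time / min: [target] / mM): 3.2: 10.8; 6.4: 26.8; 9.6: 37.5; 13: 44.3; 16: 49.1
- teal run (time / min: [target] / mM): 3.2: 47.1; 6.4: 54.5; 9.6: 59.6; 13: 65.4; 16: 65.0
- grey run (time / min: [target] / mM): 3.2: 20.5; 6.4: 37.1; 9.6: 46.2; 13: 50.0; 16: 49.3

(scatter of a reading: 1 mM)

* reaction order in [coupling partner] at the outset, round the charge of the ochre run, defined at two percent of the starting material turned into target
* target in the violet run at 16 min, as a share of the starting material charged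

- Overall: starting material + coupling partner -> target.
- Constant volume, constant temperature.
- "The second partner" is coupling partner.
- An order is taken over about fifteen percent of the charge, up and down.

**Shrinking lead.** At 3.2 min the teal run, charged like the ochre run but with 45.0 mM of target added, leads the ochre run by 36.3 mM; at 16 min its lead is 15.9 mM, which is smaller. If target forms alike in both flasks, this lead is the added target still surviving. Read as a pseudo-first-order loss, it gives 15.4 min: the target lifetime, the mean time target survives once formed.

**Usable window.** Under steady formation, the target standing at time t is the formation rate times the lifetime times (1 − exp(−t/lifetime)). At 16 min, which is 1.04 lifetimes, that window is 9.95 min. The ochre reading of 49.1 mM therefore implies average formation of 4.94 mM min⁻¹.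

**Two extremes.** The violet run holds a third of the ochre starting material, and as an estimate we carry the ochre window over to it unchanged, although it was read at a larger partner charge. If formation ignored the coupling partner, violet would form 1.65 mM min⁻¹ and stand at 32.7%, with 16.4 mM of target below the 20.0 mM charge of the limiting reagent. If formation were also proportional to the partner, violet would stand at 5.46%. The grey run lies between: 3.00 times the partner gave 1.90 times the target at 3.2 min. That is an order of 0.583, which we commit to, and with it violet comes to 11.5%.

**Forecast.** The forecast gives 0.65 and 20%, judging that “product strongly inhibits”.

**Result.** The flask gives an order of 0.48 and 13.8%, with the grey rate 1.62 times the ochre rate where the same amount of target has been made.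

    starting material → intermediate (0.08280 min⁻¹)
    intermediate + coupling partner → target (2.280 L mol⁻¹ min⁻¹)
    intermediate → side product (0.007200 min⁻¹)
    target + coupling partner → side product (0.1728 L mol⁻¹ min⁻¹)
    target → decomposed product (0.04488 min⁻¹)

In the violet run that share is 6.88 mM of target at 16 min. Our lifetime of 15.4 min was read at the ochre partner charge; at the violet charge of 20.0 mM the two target losses of the scheme give a lifetime of 20.7 min at the start of the violet run, longer than ours. With that lifetime the violet window at 16 min is 11.1 min, and the violet share means average formation of about 0.620 mM min⁻¹.

The numbers in the tables are simulated with constants of no real substance; scatter was added.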